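Slowness is the first thing to explain: why does D crawl in the alpha run while Z stands dissolved?

the same everywhere: Z 0.82 M; G 5.7 mol%

| run | J | remark | time |
|---|---|---|---|
| beta | 0.082 M | the very flask that is asked about, followed so far |  |
| alpha | 0.16 M | run made earlier |  |
| flask | 0.0820 M |  | 2.5 d |

- beta (time / h: D / %, Z / %): 2.00: 0, 95.9; 4.00: 0.2, 92.4; 5.00: 0, 90.4; 8.00: 2.1, 86.5
- alpha (time / d: D / %, Z / %): 0.333: 1.6, 86.2; 0.833: 5.1, 75.9; 1.67: 6.6, 67.2; 2.50: 8.1, 64.6

(standard deviation of a reading: 0.5 percentage points)

- given per volume of solution although it is solid: Z
- what was read earlier has a scatter of 0.5 percentage points, one standard deviation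
- at the start none of Z is in solution

- Wednesday's: doubling the amount of G, all else as stated
- Saturday's: doubling the dissolution coefficient of Z, all else as stated
- Sunday's: doubling the solubility of Z, all else as stated

1. amount of D at 2.5 d, in percent of the Z charged
2. the change that raises the amount of D at 2.5 d, in percent of the Z charged most ("none" if none brings more than 2 percentage points) (Wednesday's / Saturday's / Sunday's / none)
3. amount of D at 2.5 d, in percent of the Z charged, after Wednesday's

Is the solid too slow to feed the solution? I read dissolved Z as what is missing from Z and D together, and in the alpha run that share goes from 26.2% at 1.67 d to 27.3% at 2.50 d, about 0.224 M, while D gains 1.5 percentage points over the same stretch, so more dissolved Z stands waiting than D was made from it.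

Then what is short? The charges offer a suspect, and it is my guess: G starts chains at a charged 0.0467 M, and J may end them, so I carry the stopper ratio, 1.75 in this flask, cJ over cG as charged, against 3.42 in the alpha run.

But beta's D of 2.1% at 8.00 h stands near alpha's 1.6% at 0.333 d, so has J no effect? That gap of 0.5 points is set against a scatter of 0.5 points, so these two readings do not answer the question.

So I commit to D above alpha's 8.1% in this flask at 2.5 d. Wednesday's takes the ratio to 0.877, below one, so I rank it best and expect more than 16.2% after it.

The forecast gave 8.5%, Wednesday's and 15%, reasoning “Doubling G should nearly double D”, and it parts from my reckoning on that last number.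

The flask gives 12.1%, with Wednesday's best, gaining 25 points, and 36.7% after it.

    Q + G → E + D (k = 0.580 L mol⁻¹ h⁻¹)
    Q + E → D + E, rate k2*[E]*[Q] (k = 2.00 L mol⁻¹ h⁻¹)
    E + J → X (k = 4.80 L mol⁻¹ h⁻¹)
    Z ⇌ Q, rate k4*(cs4 - [Q]) while solid is left; crystals form when [Q] > cs4 (solubility = 0.230 M, k = 0.0800 h⁻¹)

At the ratio of 1.75, this flask at 2.5 d has 0.34% of its G left against 44% of its J, so G is the limiting reagent. The neighbour flask with 23 mol% of G has a ratio of 0.435, below one; there J is the first to run out, with 0% left, E stands at 0.0930 M, and D reaches 82.1%.

The readings were generated by integration on assumed constants; noise was put on by code.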